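Ring numbering: C1 bears the acetate, C2=C3 is the alkene, C4 the free carbinol, C5 the tertiary carbinol. Without the acetyl group the cyclopentene is meso, with a mirror plane through C5 and the midpoint of C2=C3, so C1 and C4 are enantiotopic. The route therefore cuts C1–C2 and C3–C4 together. The key step takes an acyclic malonate whose central carbon is C5, already carrying its oxygen and the tridecanoyl group masked as a dithiane. In one flask both esters are reduced to aldehydes, vinylated and acetylated, forging both bonds and both carbinol centres under control of C5. Metathesis closes C2=C3, and a lipase removes one enantiotopic acetate.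

Key step: step 2

Step 1
Reactants: 1 1,3-dithiane; 2 1-bromododecane; 3 diethyl ketomalonate (diethyl 2-oxopropanedioate)
Product: 8 diethyl 2-(2-dodecyl-1,3-dithian-2-yl)-2-[(trimethylsilyl)oxy]propanedioate, via 2-lithio-1,3-dithiane 4 (not isolated), via 2-dodecyl-1,3-dithiane 5 (not isolated), via 2-dodecyl-2-lithio-1,3-dithiane 6 (not isolated), via lithium alkoxide adduct 7 (not isolated)
Conditions: n-BuLi, THF, −30 °C, then 2, −78 °C to rt; n-BuLi, −20 °C, then 3, −78 °C; Me3SiCl, −78 °C to rt
Reagents that add atoms: chlorotrimethylsilane C[Si](C)(C)Cl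
Why: Corey-Seebach dithiane umpolung run as a one-flask linchpin sequence, in which 4 is alkylated by SN2, 5 is lithiated again, the tertiary carbanion 6 adds 1,2 to the non-enolisable, strongly electrophilic central ketone of 3 and alkoxide 7 is O-silylated, with no stereocentre formed.

Step 2
Reactants: 8 diethyl 2-(2-dodecyl-1,3-dithian-2-yl)-2-[(trimethylsilyl)oxy]propanedioate; 9 vinylmagnesium bromide
Product: 13 (3R,4r,5S)-4-(2-dodecyl-1,3-dithian-2-yl)-4-hydroxyhepta-1,6-diene-3,5-diyl diacetate (meso; both acetoxy groups anti to the tertiary hydroxyl), via dialdehyde 10 (not isolated), via bis(bromomagnesium) alkoxide 11 (not isolated), via silyl ether diacetate 12 (not isolated)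
Conditions: i-Bu2AlH (2.2 equiv), CH2Cl2, −78 °C; 9 (excess, THF), −78 to 0 °C; Ac2O, pyridine, DMAP, 0 °C to rt; 1 M HCl, THF, rt
Reagents that add atoms: acetic anhydride CC(=O)OC(C)=O
Why: i-Bu2AlH takes both ester groups of 8 to the aldehyde level at −78 °C, each formyl group of 10 accepts one vinyl group by Grignard 1,2-addition so that C1–C2 and C3–C4 arise side by side, the bis-alkoxide 11 is acetylated in the same flask, and dilute acid then removes the silyl group from 12. The closest known reaction types are the one-pot ester reduction-vinylation of α-silyloxy esters and the in situ acetylation of aluminium or magnesium alkoxides. The step closes no ring; ring closure is left to the metathesis of step 3. Each new carbinol centre (C1 and C4) is set by 1,2-induction from C5: the non-chelating OSiMe3 group lies anti to the carbonyl dipole (polar Felkin-Anh or Cornforth model) and the nucleophile enters opposite the very large dithianyl group, which places each new oxygen anti to the C5 oxygen, and because both arms answer alike the meso isomer should result and the pseudoasymmetric C5 is fixed with it. The step needs chemoselectivity (stopping at the aldehyde), served by the low temperature and the crowding around C5, and facial selectivity in the second addition, served by excess reagent in THF and the poorly coordinating silyl ether, which disfavour a magnesium chelate.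

Step 3
Reactants: 13 (3R,4r,5S)-4-(2-dodecyl-1,3-dithian-2-yl)-4-hydroxyhepta-1,6-diene-3,5-diyl diacetate
Product: 14 (1R,2r,3S)-2-(2-dodecyl-1,3-dithian-2-yl)-2-hydroxycyclopent-4-ene-1,3-diyl diacetate (meso; acetoxy groups cis to each other and to the dithianyl group, trans to the hydroxyl)
Conditions: second-generation Hoveyda-Grubbs catalyst (5 mol %), CH2Cl2, 40 °C
Reagents that add atoms: none
Why: Ring-closing metathesis of a 1,6-diene joins the two terminal alkenes to the necessarily Z C2=C3 bond of the five-membered ring, is helped by the Thorpe-Ingold effect of quaternary C5, is driven by loss of ethylene and leaves the three stereocentres untouched.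

Step 4
Reactants: 14 (1R,2r,3S)-2-(2-dodecyl-1,3-dithian-2-yl)-2-hydroxycyclopent-4-ene-1,3-diyl diacetate
Product: 15 (1R,2r,3S)-2-hydroxy-2-tridecanoylcyclopent-4-ene-1,3-diyl diacetate (meso)
Conditions: PhI(OCOCF3)2, aq. MeCN, 0 °C to rt
Reagents that add atoms: water O
Why: Oxidative dithiane hydrolysis, in which the trivalent iodine reagent activates sulfur, water attacks the thionium ion and the ketone is released under conditions that should leave the alkene, the acetates and the tertiary alcohol alone.

Step 5
Reactants: 15 (1R,2r,3S)-2-hydroxy-2-tridecanoylcyclopent-4-ene-1,3-diyl diacetate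
Product: 16 (1S,4R,5S)-4,5-dihydroxy-5-tridecanoylcyclopent-2-en-1-yl acetate (target)
Conditions: Novozym 435 (immobilised Candida antarctica lipase B), MeOH, t-BuOMe, 30 °C, stopped at the monoacetate stage
Reagents that add atoms: none
Why: Lipase-catalysed enantiotopos-selective alcoholysis of a meso-diacetate: by the Kazlauskas rule (large group = the C5 side, medium group = the vinylic CH) the enzyme should deacylate the R-configured acetoxy carbon, the sense lipases also show with the parent cis-3,5-diacetoxycyclopentene, so the S-configured acetate at C1 stays and the absolute configuration of C1, C4 and C5 is set in this one event.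

Compound list
1 | 1,3-dithiane | C1CSCSC1 | starting material
2 | 1-bromododecane | CCCCCCCCCCCCBr | starting material
3 | diethyl ketomalonate | CCOC(=O)C(=O)C(=O)OCC | starting material
4 | 2-lithio-1,3-dithiane | [Li]C1SCCCS1 | intermediate
5 | 2-dodecyl-1,3-dithiane | CCCCCCCCCCCCC1SCCCS1 | intermediate
6 | 2-dodecyl-2-lithio-1,3-dithiane | [Li]C1(CCCCCCCCCCCC)SCCCS1 | intermediate
7 | lithium alkoxide of diethyl 2-(2-dodecyl-1,3-dithian-2-yl)-2-hydroxypropanedioate | [Li+].[O-]C(C(=O)OCC)(C(=O)OCC)C1(CCCCCCCCCCCC)SCCCS1 | intermediate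
8 | diethyl 2-(2-dodecyl-1,3-dithian-2-yl)-2-[(trimethylsilyl)oxy]propanedioate | CCCCCCCCCCCCC1(SCCCS1)C(O[Si](C)(C)C)(C(=O)OCC)C(=O)OCC | intermediate
9 | vinylmagnesium bromide | C=C[Mg]Br | starting material
10 | 2-(2-dodecyl-1,3-dithian-2-yl)-2-[(trimethylsilyl)oxy]propanedial | CCCCCCCCCCCCC1(SCCCS1)C(O[Si](C)(C)C)(C=O)C=O | intermediate
11 | bis(bromomagnesium) alkoxide of (3R,4r,5S)-4-(2-dodecyl-1,3-dithian-2-yl)-4-[(trimethylsilyl)oxy]hepta-1,6-diene-3,5-diol | CCCCCCCCCCCCC1(SCCCS1)[C@](O[Si](C)(C)C)([C@H](O[Mg]Br)C=C)[C@@H](O[Mg]Br)C=C | intermediate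
12 | (3R,4r,5S)-4-(2-dodecyl-1,3-dithian-2-yl)-4-[(trimethylsilyl)oxy]hepta-1,6-diene-3,5-diyl diacetate | CCCCCCCCCCCCC1(SCCCS1)[C@](O[Si](C)(C)C)([C@H](OC(C)=O)C=C)[C@@H](OC(C)=O)C=C | intermediate
13 | (3R,4r,5S)-4-(2-dodecyl-1,3-dithian-2-yl)-4-hydroxyhepta-1,6-diene-3,5-diyl diacetate | CCCCCCCCCCCCC1(SCCCS1)[C@](O)([C@H](OC(C)=O)C=C)[C@@H](OC(C)=O)C=C | intermediate
14 | (1R,2r,3S)-2-(2-dodecyl-1,3-dithian-2-yl)-2-hydroxycyclopent-4-ene-1,3-diyl diacetate | CCCCCCCCCCCCC1(SCCCS1)[C@]2(O)[C@H](OC(C)=O)C=C[C@@H]2OC(C)=O | intermediate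
15 | (1R,2r,3S)-2-hydroxy-2-tridecanoylcyclopent-4-ene-1,3-diyl diacetate | CCCCCCCCCCCCC(=O)[C@]1(O)[C@H](OC(C)=O)C=C[C@@H]1OC(C)=O | intermediate
16 | (1S,4R,5S)-4,5-dihydroxy-5-tridecanoylcyclopent-2-en-1-yl acetate | CCCCCCCCCCCCC(=O)[C@]1(O)[C@H](O)C=C[C@@H]1OC(C)=O | target

Total step count: 5. Longest linear sequence: 5 steps (1 to 8 to 13 to 14 to 15 to 16).

Steps most likely to fail

Risk 1, step 2. Facial selectivity may erode in the second vinyl addition. The first magnesium alkoxide can chelate the remaining formyl group, so carbinol epimers would accompany the meso isomer. The fallback moves stereocontrol from C–C to C–H bond formation and acts as a stereoconvergent redox funnel. It sets out from 14, carried through step 3 as the epimer mixture, and comes back at 14.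
- K2CO3 in MeOH strips the acetates and gives the triol (1R,2r,3S)-2-(2-dodecyl-1,3-dithian-2-yl)cyclopent-4-ene-1,2,3-triol F1 beside its carbinol epimers.
- MnO2 in CH2Cl2 oxidises all of them to the one achiral ene-dione 2-(2-dodecyl-1,3-dithian-2-yl)-2-hydroxycyclopent-4-ene-1,3-dione F2.
- Luche reduction (NaBH4, CeCl3·7H2O, MeOH, −78 °C) should bring hydride to both carbonyl groups from the face opposite the dithianyl group and return F1 alone.
- Ac2O, pyridine and DMAP then give 14.

Risk 2, step 5. The enzymatic deacylation may be sluggish or unselective, because both acetates sit next to a quaternary carbon and may not fit the active site. The fallback replaces the enzyme by a reagent-controlled desymmetrisation of a prochiral diketone. It sets out from 14 and comes back at 16.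
- 14 is taken through F1 to F2 as described above.
- (R)-B-methyl CBS oxazaborolidine with catecholborane in toluene at −78 °C should reduce only the carbonyl group whose catalyst-preferred face is also the face opposite the dithianyl group. This gives the hydroxy enone (4S,5R)-5-(2-dodecyl-1,3-dithian-2-yl)-4,5-dihydroxycyclopent-2-en-1-one F3.
- Ac2O and pyridine acetylate the secondary alcohol to the acetoxy enone (1S,5R)-5-(2-dodecyl-1,3-dithian-2-yl)-5-hydroxy-4-oxocyclopent-2-en-1-yl acetate F4.
- Luche reduction, again anti to the dithianyl group, gives the monoacetate (1S,4R,5S)-5-(2-dodecyl-1,3-dithian-2-yl)-4,5-dihydroxycyclopent-2-en-1-yl acetate F5.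
- PhI(OCOCF3)2 in aq. MeCN unmasks the ketone and gives 16.

Risk 3, step 3. The ruthenium carbene may be deactivated by chelation to the dithiane sulfur atoms. The fallback removes sulfur before the metathesis. It sets out from 13 and comes back at 15.
- PhI(OCOCF3)2 in aq. MeCN converts 13 into the keto diene (3R,4r,5S)-4-hydroxy-4-tridecanoylhepta-1,6-diene-3,5-diyl diacetate F6.
- Ring-closing metathesis of this sulfur-free diene with the same catalyst gives 15.

Further compounds
F1 | step 2 | (1R,2r,3S)-2-(2-dodecyl-1,3-dithian-2-yl)cyclopent-4-ene-1,2,3-triol | CCCCCCCCCCCCC1(SCCCS1)[C@]2(O)[C@H](O)C=C[C@@H]2O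
F2 | step 2 | 2-(2-dodecyl-1,3-dithian-2-yl)-2-hydroxycyclopent-4-ene-1,3-dione | CCCCCCCCCCCCC1(SCCCS1)C2(O)C(=O)C=CC2=O
F3 | step 5 | (4S,5R)-5-(2-dodecyl-1,3-dithian-2-yl)-4,5-dihydroxycyclopent-2-en-1-one | CCCCCCCCCCCCC1(SCCCS1)[C@]2(O)C(=O)C=C[C@@H]2O
F4 | step 5 | (1S,5R)-5-(2-dodecyl-1,3-dithian-2-yl)-5-hydroxy-4-oxocyclopent-2-en-1-yl acetate | CCCCCCCCCCCCC1(SCCCS1)[C@]2(O)C(=O)C=C[C@@H]2OC(C)=O
F5 | step 5 | (1S,4R,5S)-5-(2-dodecyl-1,3-dithian-2-yl)-4,5-dihydroxycyclopent-2-en-1-yl acetate | CCCCCCCCCCCCC1(SCCCS1)[C@]2(O)[C@H](O)C=C[C@@H]2OC(C)=O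
F6 | step 3 | (3R,4r,5S)-4-hydroxy-4-tridecanoylhepta-1,6-diene-3,5-diyl diacetate | CCCCCCCCCCCCC(=O)[C@](O)([C@H](OC(C)=O)C=C)[C@@H](OC(C)=O)C=C
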